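**Retrosynthetic overview**

1. The 4-hydroxybenzoate is attached last, by Mitsunobu esterification with inversion at the acyloxy carbon C6, so the immediate precursor is the bicyclic C6-epimeric diol 13.
2. Key disconnection: the seven-membered ring is opened at the bond between the methyl-bearing alkene carbon C8 and the neighbouring ring CH2 (C9), together with the C1–C10 bond. Diol 13 then comes from methylidenecyclopentane/(Z)-alkenyl iodide 10, vinylboronate 11 (supplying C9–C10) and one hydrogen atom, joined in one flask (Fe(acac)3/PhSiH3 radical hydroalkylation, then Pd(OAc)2/RuPhos coupling).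
3. Enabling feature: the angular methyl on the quaternary ring-fusion carbon C1 is the Markovnikov hydrogen-atom adduct of an exocyclic methylene. C1 is linked to the trisubstituted C7=C8 alkene of the seven-membered ring by exactly a CH2CH2 bridge, and C8 lies cis to the C6 carbinol across that alkene, so a two-carbon vinylboron linchpin and a (Z)-iodoalkene made from a propargylic alcohol map onto the ring.
4. Alkenyl iodide 10 comes from Red-Al/I2 on enyne diol 8, which comes from a [2,3]-Wittig rearrangement of propargyl ether 7 (sets C5, C6 and the exocyclic methylene). Ether 7 comes from vinyl epoxide 5, made by asymmetric epoxidation (sets C4) and methylenation of 3-isopropylcyclopentenone 3.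
5. Ring order: the five-membered ring is present from the start (3-ethoxycyclopentenone 1); the seven-membered ring is closed last, in the key step.

Key step: step 7

Remark: locants in the text are daucane locants (C1 ring-fusion carbon with the angular methyl, C4 isopropyl carbinol, C5 ring-fusion CH, C6 acyloxy carbon, C7=C8 alkene with the methyl on C8, C9 and C10 the CH2CH2 bridge).

Remark (assumption): the [2,3]-Wittig rearrangement of step 5 is assumed to follow the usual rule that an E-type allyl unit gives the anti product. C6 is therefore made as the epimer and is inverted in step 8.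

**Route**

Step 1
Reactants: 1 3-ethoxycyclopent-2-en-1-one
Product: 3 3-(propan-2-yl)cyclopent-2-en-1-one, via carbinol adduct 2 (not isolated)
Conditions: i-PrMgCl, THF, −78 to 0 °C; then 1 M HCl, rt
Reagents that add atoms: isopropylmagnesium chloride, CC(C)[Mg]Cl
Why: Stork–Danheiser transposition: 1,2-addition to the vinylogous ester and acid-induced loss of ethanol should give the β-isopropyl enone; no stereocenter is formed.

Step 2
Reactants: 3 3-(propan-2-yl)cyclopent-2-en-1-one
Product: 4 (1S,5R)-5-(propan-2-yl)-6-oxabicyclo[3.1.0]hexan-2-one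
Conditions: 9-amino-9-deoxy-epi-quinine·2CF3CO2H (10 mol%), 50% aq. H2O2, dioxane, 35 °C
Reagents that add atoms: hydrogen peroxide, OO
Why: Amine-catalysed asymmetric Weitz–Scheffer epoxidation through a chiral iminium ion, in which hydroperoxide adds to one face of the β-carbon and fixes the tertiary C–O stereocenter C4; the quinidine-derived pseudoenantiomer is used instead if that is the one delivering (1S,5R)-4.

Step 3
Reactants: 4 (1S,5R)-5-(propan-2-yl)-6-oxabicyclo[3.1.0]hexan-2-one
Product: 5 (1R,5R)-4-methylidene-1-(propan-2-yl)-6-oxabicyclo[3.1.0]hexane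
Conditions: Ph3PCH3Br, KOt-Bu, THF, 0 °C
Reagents that add atoms: methyltriphenylphosphonium bromide, C[P+](c1ccccc1)(c1ccccc1)c1ccccc1.[Br-]
Why: Wittig methylenation of the epoxy ketone with the non-stabilised ylide should leave the epoxide and its configuration untouched (the descriptor changes only through CIP priorities).

Step 4
Reactants: 5 (1R,5R)-4-methylidene-1-(propan-2-yl)-6-oxabicyclo[3.1.0]hexane; 6 but-2-yn-1-ol
Product: 7 (1R)-3-[(but-2-yn-1-yloxy)methyl]-1-(propan-2-yl)cyclopent-2-en-1-ol
Conditions: Pd(PPh3)4 (5 mol%), 6 (5 equiv), THF, 0 °C to rt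
Reagents that add atoms: none
Why: Tsuji–Trost-type allylic etherification: zerovalent palladium opens the vinyl epoxide at the allylic C–O bond, and the alkoxide of 6 should attack the unhindered exocyclic CH2 terminus of the π-allyl (formal SN2′, 1,4-addition); the tertiary C4–O bond is not broken, so C4 is retained.

Step 5
Reactants: 7 (1R)-3-[(but-2-yn-1-yloxy)methyl]-1-(propan-2-yl)cyclopent-2-en-1-ol
Product: 8 (1S)-1-[(1S,2R)-2-hydroxy-5-methylidene-2-(propan-2-yl)cyclopentyl]but-2-yn-1-ol
Conditions: n-BuLi (2.3 equiv), THF, −78 °C; then aq. NH4Cl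
Reagents that add atoms: none
Why: [2,3]-Wittig rearrangement of the propargylic carbanion forms C5–C6 and moves the alkene to the exocyclic methylene; the new bond should enter the cyclopentene face cis to the lithium alkoxide (anti to isopropyl), and the ring-fixed E-type alkene should give the anti C4/C6–O relationship through the envelope transition state, which is the C6 epimer of the target.

Step 6
Reactants: 8 (1S)-1-[(1S,2R)-2-hydroxy-5-methylidene-2-(propan-2-yl)cyclopentyl]but-2-yn-1-ol
Product: 10 (1S,2Z)-1-[(1S,2R)-2-hydroxy-5-methylidene-2-(propan-2-yl)cyclopentyl]-3-iodobut-2-en-1-ol, via cyclic alkenylalanate 9 (not isolated)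
Conditions: NaAlH2(OCH2CH2OMe)2 (Red-Al, 3 equiv), THF, 0 °C to rt; EtOAc; then I2, −78 to 0 °C
Reagents that add atoms: iodine, II
Why: Hydroxyl-directed trans-hydroalumination of the propargylic alcohol puts hydride on the proximal and aluminium on the distal, methyl-bearing alkyne carbon within a five-membered oxa-alanate, and iodinolysis with retention should give the (Z)-iodoalkene with iodine cis to the carbinol; the unactivated methylidene is inert.

Step 7
Reactants: 10 (1S,2Z)-1-[(1S,2R)-2-hydroxy-5-methylidene-2-(propan-2-yl)cyclopentyl]-3-iodobut-2-en-1-ol; 11 4,4,5,5-tetramethyl-2-vinyl-1,3,2-dioxaborolane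
Product: 13 (3R,3aS,4R,8aS)-6,8a-dimethyl-3-(propan-2-yl)-1,2,3,3a,4,7,8,8a-octahydroazulene-3,4-diol, via alkylboronate 12 (not isolated)
Conditions: Fe(acac)3 (30 mol%), PhSiH3, 11 (4 equiv), EtOH/THF, 60 °C; volatiles including excess 11 removed in vacuo; then Pd(OAc)2 (10 mol%), RuPhos (20 mol%), aq. K3PO4, toluene/THF (0.005 M), 80 °C
Reagents that add atoms: none
Why: Proposed new method: an iron hydride generated from Fe(acac)3 and PhSiH3 should transfer a hydrogen atom to the CH2 terminus of the exocyclic methylene of 10, the tertiary cyclopentyl radical adds to vinylboronate 11 and the α-boryl radical is quenched by hydrogen transfer to give primary alkylboronate 12, whose C–B bond is then coupled with the (Z)-alkenyl iodide by zerovalent palladium (oxidative addition, base-assisted transmetalation, reductive elimination). The closest known reaction types are the iron-hydride reductive coupling of 1,1-disubstituted alkenes with electron-poor alkenes, Giese additions of tertiary radicals to vinylboronic esters under photoredox conditions and the intramolecular B-alkyl Suzuki–Miyaura coupling; new is the use of a vinylboronate as acceptor for a radical made by hydrogen-atom transfer and the telescoping of both events into one formal (5+2) annulation. The seven-membered ring is closed in the palladium stage by sp3–sp2 reductive elimination from an eight-membered palladacycle, so the alkene stays where the iodide was and keeps its cis geometry inside the ring. The only new stereocenter, the quaternary C1, is set in the radical addition: the acceptor should approach the planar ring radical anti to the branched iodoalkenyl carbinol chain on the neighbouring C5, placing the CH2CH2B arm trans to that chain and the new methyl cis to it, which is the trans ring fusion. The step needs intermolecular trapping of the tertiary radical to outrun its reduction, and quenching of the α-boryl radical to outrun 6-exo attack on the iodoalkene; it relies on excess 11, on the boron-stabilised and therefore slowly cyclising adduct radical, and on faster hydrogen-atom transfer to the 1,1-disubstituted alkene than to the iodo-substituted trisubstituted one, and excess 11 must be stripped before Pd(OAc)2 is added so that only the sp3 boronate couples.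

Step 8
Reactants: 13 (3R,3aS,4R,8aS)-6,8a-dimethyl-3-(propan-2-yl)-1,2,3,3a,4,7,8,8a-octahydroazulene-3,4-diol; 14 4-(acetyloxy)benzoic acid
Product: 15 (3R,3aS,4S,8aS)-3-hydroxy-6,8a-dimethyl-3-(propan-2-yl)-1,2,3,3a,4,7,8,8a-octahydroazulen-4-yl 4-(acetyloxy)benzoate
Conditions: PPh3, DIAD, toluene, 0 °C to rt
Reagents that add atoms: none
Why: Mitsunobu esterification: the secondary, pseudoaxial allylic alcohol is activated as its oxyphosphonium ion and displaced by the carboxylate with inversion (SN2), which should set the required C6 configuration while the tertiary alcohol stays inert.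

Step 9
Reactants: 15 (3R,3aS,4S,8aS)-3-hydroxy-6,8a-dimethyl-3-(propan-2-yl)-1,2,3,3a,4,7,8,8a-octahydroazulen-4-yl 4-(acetyloxy)benzoate
Product: 16 (3R,3aS,4S,8aS)-3-hydroxy-6,8a-dimethyl-3-(propan-2-yl)-1,2,3,3a,4,7,8,8a-octahydroazulen-4-yl 4-hydroxybenzoate
Conditions: K2CO3 (0.2 equiv), MeOH, 0 °C
Reagents that add atoms: none
Why: Chemoselective transesterification: the aryl acetate should be methanolysed far faster than the hindered secondary benzoate, which is further deactivated once the para-phenoxide forms.

**Compound list**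

1 | 3-ethoxycyclopent-2-en-1-one | CCOC1=CC(=O)CC1 | starting material
2 | 3-ethoxy-1-(propan-2-yl)cyclopent-2-en-1-ol (racemic, formed as its magnesium alkoxide) | CCOC1=CC(O)(C(C)C)CC1 | intermediate
3 | 3-(propan-2-yl)cyclopent-2-en-1-one | CC(C)C1=CC(=O)CC1 | intermediate
4 | (1S,5R)-5-(propan-2-yl)-6-oxabicyclo[3.1.0]hexan-2-one | O=C1CC[C@]2(C(C)C)O[C@H]12 | intermediate
5 | (1R,5R)-4-methylidene-1-(propan-2-yl)-6-oxabicyclo[3.1.0]hexane | C=C1CC[C@]2(C(C)C)O[C@H]12 | intermediate
6 | but-2-yn-1-ol | CC#CCO | starting material
7 | (1R)-3-[(but-2-yn-1-yloxy)methyl]-1-(propan-2-yl)cyclopent-2-en-1-ol | CC#CCOCC1=C[C@](O)(C(C)C)CC1 | intermediate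
8 | (1S)-1-[(1S,2R)-2-hydroxy-5-methylidene-2-(propan-2-yl)cyclopentyl]but-2-yn-1-ol | CC#C[C@@H](O)[C@@H]1C(=C)CC[C@@]1(O)C(C)C | intermediate
9 | sodium cyclic (Z)-alkenylalanate of 8 (five-membered O–Al–C=C–C ring, two 2-methoxyethoxy groups on aluminium; drawn with the tertiary hydroxyl free) | CC1=C[C@H]([C@@H]2C(=C)CC[C@@]2(O)C(C)C)O[Al-]1(OCCOC)OCCOC.[Na+] | intermediate
10 | (1S,2Z)-1-[(1S,2R)-2-hydroxy-5-methylidene-2-(propan-2-yl)cyclopentyl]-3-iodobut-2-en-1-ol | C/C(I)=C/[C@@H](O)[C@@H]1C(=C)CC[C@@]1(O)C(C)C | intermediate
11 | 4,4,5,5-tetramethyl-2-vinyl-1,3,2-dioxaborolane | C=CB1OC(C)(C)C(C)(C)O1 | starting material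
12 | (1S,2Z)-1-[(1S,2R,5S)-2-hydroxy-5-methyl-2-(propan-2-yl)-5-[2-(4,4,5,5-tetramethyl-1,3,2-dioxaborolan-2-yl)ethyl]cyclopentyl]-3-iodobut-2-en-1-ol | C/C(I)=C/[C@@H](O)[C@@H]1[C@@](C)(CCB2OC(C)(C)C(C)(C)O2)CC[C@@]1(O)C(C)C | intermediate
13 | (3R,3aS,4R,8aS)-6,8a-dimethyl-3-(propan-2-yl)-1,2,3,3a,4,7,8,8a-octahydroazulene-3,4-diol | CC1=C[C@@H](O)[C@@H]2[C@@](C)(CC1)CC[C@@]2(O)C(C)C | intermediate
14 | 4-(acetyloxy)benzoic acid | CC(=O)Oc1ccc(cc1)C(=O)O | starting material
15 | (3R,3aS,4S,8aS)-3-hydroxy-6,8a-dimethyl-3-(propan-2-yl)-1,2,3,3a,4,7,8,8a-octahydroazulen-4-yl 4-(acetyloxy)benzoate | CC1=C[C@H](OC(=O)c2ccc(OC(C)=O)cc2)[C@@H]2[C@@](C)(CC1)CC[C@@]2(O)C(C)C | intermediate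
16 | (3R,3aS,4S,8aS)-3-hydroxy-6,8a-dimethyl-3-(propan-2-yl)-1,2,3,3a,4,7,8,8a-octahydroazulen-4-yl 4-hydroxybenzoate | CC1=C[C@H](OC(=O)c2ccc(O)cc2)[C@@H]2[C@@](C)(CC1)CC[C@@]2(O)C(C)C | target

Total step count: 9. Longest linear sequence: 9 steps (1 to 16).

**Steps most likely to fail**

Step 7 (carries the label). The vinylboronate may be consumed unproductively by hydrogen-atom transfer. The α-boryl adduct radical may be quenched too slowly and cyclise 6-exo onto the iodoalkene. Residual iron and silane may cause hydrodeiodination in the palladium stage. The fallback uses known chemistry and sets out from 10. Iron-hydride reductive coupling with methyl acrylate (Fe(acac)3, PhSiH3, EtOH, 60 °C), where the ester-stabilised adduct radical is reduced quickly, should give methyl 3-[(1R,2S,3R)-3-hydroxy-2-[(1S,2Z)-1-hydroxy-3-iodobut-2-en-1-yl]-1-methyl-3-(propan-2-yl)cyclopentyl]propanoate F1. Saponification (LiOH, THF/H2O) should give the corresponding propanoic acid F2. N-Hydroxyphthalimide and N,N′-diisopropylcarbodiimide should give the 1,3-dioxoisoindolin-2-yl ester F3. Light-driven decarboxylative borylation (bis(catecholato)diboron, DMAc, blue LEDs; then pinacol, Et3N) comes back to the route at 12, now isolated and purified. Compound 12 is then cyclised to 13 under the Pd(OAc)2/RuPhos/K3PO4 conditions of step 7, a B-alkyl Suzuki–Miyaura coupling.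

Step 4. The aliphatic alkoxide may attack the π-allyl intermediate too slowly, so that isomerisation of the vinyl epoxide (β-hydride elimination to dienol or enone) or attack at the ring terminus takes over. The fallback sets out from 5. Addition of acetic acid catalysed by Pd(PPh3)4 (THF, 0 °C), a well-behaved 1,4-opening with a carboxylate, should give [(3R)-3-hydroxy-3-(propan-2-yl)cyclopent-1-en-1-yl]methyl acetate F4. Methanolysis (K2CO3, MeOH) should give (1R)-3-(hydroxymethyl)-1-(propan-2-yl)cyclopent-2-en-1-ol F5. Selective O-alkylation of the primary allylic hydroxyl (NaH, 1-bromobut-2-yne, THF, 0 °C) comes back to the route at 7.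

Step 8. Activation of the hindered pseudoaxial allylic alcohol may lead to anti-elimination towards a diene or to allylic transposition instead of clean inversion.

**Further compounds**

F1 | step 7 | methyl 3-[(1R,2S,3R)-3-hydroxy-2-[(1S,2Z)-1-hydroxy-3-iodobut-2-en-1-yl]-1-methyl-3-(propan-2-yl)cyclopentyl]propanoate | C/C(I)=C/[C@@H](O)[C@@H]1[C@@](C)(CCC(=O)OC)CC[C@@]1(O)C(C)C
F2 | step 7 | 3-[(1R,2S,3R)-3-hydroxy-2-[(1S,2Z)-1-hydroxy-3-iodobut-2-en-1-yl]-1-methyl-3-(propan-2-yl)cyclopentyl]propanoic acid | C/C(I)=C/[C@@H](O)[C@@H]1[C@@](C)(CCC(=O)O)CC[C@@]1(O)C(C)C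
F3 | step 7 | 1,3-dioxoisoindolin-2-yl 3-[(1R,2S,3R)-3-hydroxy-2-[(1S,2Z)-1-hydroxy-3-iodobut-2-en-1-yl]-1-methyl-3-(propan-2-yl)cyclopentyl]propanoate | C/C(I)=C/[C@@H](O)[C@@H]1[C@@](C)(CCC(=O)ON2C(=O)c3ccccc3C2=O)CC[C@@]1(O)C(C)C
F4 | step 4 | [(3R)-3-hydroxy-3-(propan-2-yl)cyclopent-1-en-1-yl]methyl acetate | CC(=O)OCC1=C[C@](O)(C(C)C)CC1
F5 | step 4 | (1R)-3-(hydroxymethyl)-1-(propan-2-yl)cyclopent-2-en-1-ol | OCC1=C[C@](O)(C(C)C)CC1
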